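## Retrosynthetic overview

1. Target ⇐ Raney Ni hydrogenolysis (two C–S, two O–benzyl bonds) of a cis-fused 2,4-diaryl-3-oxa-7-thiabicyclo[3.3.0]octane; the CH2–S–CH2 unit is the latent cis-3,4-dimethyl pair.
2. Thiabicycle ⇐ radical bicyclization of an (S,R)-bis(1-arylallyl) ether with a one-sulfur donor; the oxolane C3–C4 bond and both C–S bonds of the thiolane form in one operation, and the two ether stereocenters set the two ring-fusion centers.
3. Bis-allylic ether ⇐ iridium-catalyzed asymmetric allylic etherification of the (E)-cinnamyl carbonate of the trioxygenated ring with the cuprous alkoxide of the (S)-aryl vinyl carbinol of the guaiacyl ring.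
4. Fragments ⇐ O-benzylvanillin (vinyl Grignard, lipase resolution) and 3-hydroxy-4,5-dimethoxybenzaldehyde (benzylation/olefination, reduction, carbonate).
5. Ring order: oxolane and temporary thiolane are closed together in the key step; the thiolane is opened in the last step; both arenes are bought.

Assumption: L is the phosphoramidite from (R)-BINOL and bis[(R)-1-phenylethyl]amine, i.e. (Ra,Rc,Rc), taken to give the (R)-configured branched ether from an (E)-cinnamyl carbonate; if a test run shows the opposite sense, its mirror image is used.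

## Route

Step 1
Reactants: 1 4-(benzyloxy)-3-methoxybenzaldehyde (O-benzylvanillin)
Product: 2 rac-1-[4-(benzyloxy)-3-methoxyphenyl]prop-2-en-1-ol
Conditions: CH2=CHMgBr, THF, −78 to 0 °C; aq. NH4Cl
Reagents that add atoms: vinylmagnesium bromide, C=C[Mg]Br
Why: Grignard 1,2-addition to the aryl aldehyde gives the racemic aryl vinyl carbinol, which is resolved in the next step.

Step 2
Reactants: 2 rac-1-[4-(benzyloxy)-3-methoxyphenyl]prop-2-en-1-ol
Product: 3 (1S)-1-[4-(benzyloxy)-3-methoxyphenyl]prop-2-en-1-ol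
Conditions: Novozym 435 (immobilized Candida antarctica lipase B), vinyl acetate, MTBE, 30 °C, to ca. 55% conversion
Reagents that add atoms: none
Why: Lipase-catalyzed kinetic resolution by transesterification (Kazlauskas rule, aryl large and vinyl medium) acylates the (R)-alcohol and leaves the (S)-alcohol, which carries the configuration of C2 of the target, in high ee.

Step 3
Reactants: 4 3-hydroxy-4,5-dimethoxybenzaldehyde
Product: 6 ethyl (E)-3-[3-(benzyloxy)-4,5-dimethoxyphenyl]prop-2-enoate, via O-benzyl aldehyde 5 (not isolated)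
Conditions: BnBr (1.05 equiv), K2CO3, MeCN, 60 °C; then (EtO)2P(O)CH2CO2Et, DBU (cat.), 50 °C
Reagents that add atoms: benzyl bromide, BrCc1ccccc1; triethyl phosphonoacetate, CCOC(=O)CP(=O)(OCC)OCC
Why: Williamson etherification of the phenol is followed in the same flask by Horner–Wadsworth–Emmons olefination, which gives the (E)-enoate from the stabilized phosphonate anion.

Step 4
Reactants: 6 ethyl (E)-3-[3-(benzyloxy)-4,5-dimethoxyphenyl]prop-2-enoate
Product: 7 (E)-3-[3-(benzyloxy)-4,5-dimethoxyphenyl]prop-2-en-1-ol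
Conditions: i-Bu2AlH (2.3 equiv), CH2Cl2, −78 °C; aq. potassium sodium tartrate
Reagents that add atoms: none
Why: 1,2-Hydride reduction of the conjugated ester gives the allylic alcohol without touching the alkene or the benzyl ether.

Step 5
Reactants: 7 (E)-3-[3-(benzyloxy)-4,5-dimethoxyphenyl]prop-2-en-1-ol
Product: 8 tert-butyl (E)-3-[3-(benzyloxy)-4,5-dimethoxyphenyl]prop-2-en-1-yl carbonate
Conditions: Boc2O, n-Bu4NHSO4 (cat.), aq. NaOH, CH2Cl2, 0 °C to rt
Reagents that add atoms: di-tert-butyl dicarbonate, CC(C)(C)OC(=O)OC(=O)OC(C)(C)C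
Why: Phase-transfer O-acylation gives the linear allylic carbonate, whose leaving group releases only non-nucleophilic tert-butoxide in the next step.

Step 6
Reactants: 3 (1S)-1-[4-(benzyloxy)-3-methoxyphenyl]prop-2-en-1-ol; 8 tert-butyl (E)-3-[3-(benzyloxy)-4,5-dimethoxyphenyl]prop-2-en-1-yl carbonate
Product: 11 4-[(1S)-1-{[(1R)-1-[3-(benzyloxy)-4,5-dimethoxyphenyl]prop-2-en-1-yl]oxy}prop-2-en-1-yl]-1-(benzyloxy)-2-methoxybenzene, via lithium alkoxide 9 (not isolated), via cuprous alkoxide 10 (not isolated)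
Conditions: n-BuLi, THF, 0 °C; CuI, rt; then 8 (1.2 equiv), [Ir(cod)Cl]2 (2 mol %), (Ra,Rc,Rc)-L (4 mol %, pre-activated with n-PrNH2), THF, rt; aq. NH4Cl
Reagents that add atoms: none
Why: Iridium-catalyzed asymmetric allylic etherification (Hartwig type) with a cuprous alkoxide attacks the aryl-substituted allyl terminus, so the branched ether forms and its new (R) center is set by catalyst control while the (S) center of 3 is a spectator.

Step 7
Reactants: 11 4-[(1S)-1-{[(1R)-1-[3-(benzyloxy)-4,5-dimethoxyphenyl]prop-2-en-1-yl]oxy}prop-2-en-1-yl]-1-(benzyloxy)-2-methoxybenzene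
Product: 12 (1S,2S,4R,5R)-2-[4-(benzyloxy)-3-methoxyphenyl]-4-[3-(benzyloxy)-4,5-dimethoxyphenyl]-3-oxa-7-thiabicyclo[3.3.0]octane (cis-fused; both aryl groups trans to the thiolane ring)
Conditions: (t-BuS)2 (3 equiv), hν (300 nm, Pyrex), PhH (0.01 M), 60 °C, Ar
Reagents that add atoms: di-tert-butyl disulfide, CC(C)(C)SSC(C)(C)C
Why: Proposed new method: a photogenerated tert-butylthiyl radical adds to a terminal alkene carbon, the secondary radical closes 5-exo-trig onto the other vinyl group through a Beckwith–Houk chair with both aryl groups pseudo-equatorial (so the two new ring-fusion centers are cis to each other and trans to both aryl groups, 1S and 5R), and the primary radical, held next to the sulfide in a medium free of good hydrogen donors, displaces tert-butyl radical by intramolecular homolytic substitution at sulfur to close the thiolane; the closest known reactions are thiyl-radical (thiol–ene) cyclization of 1,6-dienes and thiolane formation from 4-(tert-butylthio)butyl radicals.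

Step 8
Reactants: 12 (1S,2S,4R,5R)-2-[4-(benzyloxy)-3-methoxyphenyl]-4-[3-(benzyloxy)-4,5-dimethoxyphenyl]-3-oxa-7-thiabicyclo[3.3.0]octane
Product: 13 5-[(2R,3R,4S,5S)-5-(4-hydroxy-3-methoxyphenyl)-3,4-dimethyloxolan-2-yl]-2,3-dimethoxyphenol (CNP0022199.2)
Conditions: Raney Ni (W-2, excess, washed neutral), H2 (1 atm), EtOH–THF, 50 °C
Reagents that add atoms: none
Why: Raney Ni reductive desulfurization cleaves both C–S bonds to unveil the two cis methyl groups and hydrogenolyzes both aryl benzyl ethers in the same operation, without touching any stereocenter.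

## Compound list

1 | 4-(benzyloxy)-3-methoxybenzaldehyde | COc1cc(C=O)ccc1OCc1ccccc1 | starting material
2 | rac-1-[4-(benzyloxy)-3-methoxyphenyl]prop-2-en-1-ol | COc1cc(C(O)C=C)ccc1OCc1ccccc1 | intermediate
3 | (1S)-1-[4-(benzyloxy)-3-methoxyphenyl]prop-2-en-1-ol | COc1cc([C@H](C=C)O)ccc1OCc1ccccc1 | intermediate
4 | 3-hydroxy-4,5-dimethoxybenzaldehyde | COc1cc(C=O)cc(O)c1OC | starting material
5 | 3-(benzyloxy)-4,5-dimethoxybenzaldehyde | COc1cc(C=O)cc(OCc2ccccc2)c1OC | intermediate (not isolated)
6 | ethyl (E)-3-[3-(benzyloxy)-4,5-dimethoxyphenyl]prop-2-enoate | CCOC(=O)/C=C/c1cc(OC)c(OC)c(OCc2ccccc2)c1 | intermediate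
7 | (E)-3-[3-(benzyloxy)-4,5-dimethoxyphenyl]prop-2-en-1-ol | OC/C=C/c1cc(OC)c(OC)c(OCc2ccccc2)c1 | intermediate
8 | tert-butyl (E)-3-[3-(benzyloxy)-4,5-dimethoxyphenyl]prop-2-en-1-yl carbonate | CC(C)(C)OC(=O)OC/C=C/c1cc(OC)c(OC)c(OCc2ccccc2)c1 | intermediate
9 | lithium (1S)-1-[4-(benzyloxy)-3-methoxyphenyl]prop-2-en-1-olate | COc1cc([C@H](C=C)O[Li])ccc1OCc1ccccc1 | intermediate (not isolated)
10 | cuprous (1S)-1-[4-(benzyloxy)-3-methoxyphenyl]prop-2-en-1-olate | COc1cc([C@H](C=C)O[Cu])ccc1OCc1ccccc1 | intermediate (not isolated)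
11 | 4-[(1S)-1-{[(1R)-1-[3-(benzyloxy)-4,5-dimethoxyphenyl]prop-2-en-1-yl]oxy}prop-2-en-1-yl]-1-(benzyloxy)-2-methoxybenzene | COc1cc([C@H](C=C)O[C@H](C=C)c2cc(OC)c(OC)c(OCc3ccccc3)c2)ccc1OCc1ccccc1 | intermediate
12 | (1S,2S,4R,5R)-2-[4-(benzyloxy)-3-methoxyphenyl]-4-[3-(benzyloxy)-4,5-dimethoxyphenyl]-3-oxa-7-thiabicyclo[3.3.0]octane | COc1cc([C@H]2O[C@@H](c3cc(OC)c(OC)c(OCc4ccccc4)c3)[C@H](CS5)[C@@H]2C5)ccc1OCc1ccccc1 | intermediate
13 | (2S,3S,4R,5R)-2-(4-hydroxy-3-methoxyphenyl)-5-(3-hydroxy-4,5-dimethoxyphenyl)-3,4-dimethyloxolane (2,3-trans, 3,4-cis, 4,5-trans) | COc1cc([C@H]2O[C@@H](c3cc(O)c(OC)c(OC)c3)[C@H](C)[C@@H]2C)ccc1O | target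

## Step count and risks

Total steps: 8. Longest linear sequence: 6 steps (4 → 6 → 7 → 8 → 11 → 12 → 13).

**Step 7 (most likely to fail).** The ring closure onto sulfur is slow compared with the 5-exo step and has not been shown as part of such a cascade. The primary radical may instead be trapped by disulfide or by adventitious thiol, and thiyl radicals may abstract the doubly activated C–H next to oxygen. The fallback sets out from 11 and gives up the second ring closure. Thioacetic acid (CH3COSH, AIBN, PhH, 80 °C) is used in a conventional thiol–ene radical cyclization, in which the cyclized radical is quenched by hydrogen transfer from the thioacid. This gives S-{[(2S,3S,4R,5R)-2-[4-(benzyloxy)-3-methoxyphenyl]-5-[3-(benzyloxy)-4,5-dimethoxyphenyl]-4-methyloxolan-3-yl]methyl} ethanethioate F1 together with its regioisomer S-{[(2R,3R,4S,5S)-5-[4-(benzyloxy)-3-methoxyphenyl]-2-[3-(benzyloxy)-4,5-dimethoxyphenyl]-4-methyloxolan-3-yl]methyl} ethanethioate F2, set by the same chair transition state. The mixture is submitted to the Raney Ni/H2 conditions of step 8, which remove the thioacetate sulfur and both benzyl groups, and the fallback comes back to the route at 13.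

**Step 8.** Raney Ni may also hydrogenolyze the benzylic C–O bonds of the oxolane once the phenols are free, or stop short of full C–S cleavage. The fallback sets out from 12 and separates the two reductions. Nickel boride (Ni2B, made in the flask from NiCl2·6H2O and NaBH4, MeOH–THF, 0 °C to rt) cleaves only the C–S bonds and gives (2S,3S,4R,5R)-2-[4-(benzyloxy)-3-methoxyphenyl]-5-[3-(benzyloxy)-4,5-dimethoxyphenyl]-3,4-dimethyloxolane F3. The benzyl ethers are then removed by transfer hydrogenolysis (Pd(OH)2/C, cyclohexa-1,4-diene, EtOH, rt), and the fallback comes back to the route at 13.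

**Step 6.** A hindered secondary alkoxide and an electron-rich cinnamyl unit may give linear ether, low diastereoselectivity or re-ionization of the product. The fallback sets out from 5, obtained by working up step 3 before the phosphonate is added, and replaces catalyst control by a stereospecific coupling. Catalytic asymmetric vinylation ((CH2=CH)2Zn, (+)-DAIB (cat.), toluene, 0 °C) gives (1R)-1-[3-(benzyloxy)-4,5-dimethoxyphenyl]prop-2-en-1-ol F4. Acylation (ClCO2Me, pyridine, CH2Cl2, 0 °C) gives methyl (1R)-1-[3-(benzyloxy)-4,5-dimethoxyphenyl]prop-2-en-1-yl carbonate F5. Rhodium-catalyzed allylic etherification (RhCl(PPh3)3, P(OMe)3, THF, 0 °C) with cuprous alkoxide 10, made from 3 as in step 6, proceeds with net retention at the carbonate carbon, and the fallback comes back to the route at 11.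

## Further compounds

F1 | step 7 | S-{[(2S,3S,4R,5R)-2-[4-(benzyloxy)-3-methoxyphenyl]-5-[3-(benzyloxy)-4,5-dimethoxyphenyl]-4-methyloxolan-3-yl]methyl} ethanethioate | COc1cc([C@H]2O[C@@H](c3cc(OC)c(OC)c(OCc4ccccc4)c3)[C@H](C)[C@@H]2CSC(C)=O)ccc1OCc1ccccc1
F2 | step 7 | S-{[(2R,3R,4S,5S)-5-[4-(benzyloxy)-3-methoxyphenyl]-2-[3-(benzyloxy)-4,5-dimethoxyphenyl]-4-methyloxolan-3-yl]methyl} ethanethioate | COc1cc([C@H]2O[C@@H](c3cc(OC)c(OC)c(OCc4ccccc4)c3)[C@H](CSC(C)=O)[C@@H]2C)ccc1OCc1ccccc1
F3 | step 8 | (2S,3S,4R,5R)-2-[4-(benzyloxy)-3-methoxyphenyl]-5-[3-(benzyloxy)-4,5-dimethoxyphenyl]-3,4-dimethyloxolane | COc1cc([C@H]2O[C@@H](c3cc(OC)c(OC)c(OCc4ccccc4)c3)[C@H](C)[C@@H]2C)ccc1OCc1ccccc1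
F4 | step 6 | (1R)-1-[3-(benzyloxy)-4,5-dimethoxyphenyl]prop-2-en-1-ol | O[C@H](C=C)c1cc(OC)c(OC)c(OCc2ccccc2)c1
F5 | step 6 | methyl (1R)-1-[3-(benzyloxy)-4,5-dimethoxyphenyl]prop-2-en-1-yl carbonate | COC(=O)O[C@H](C=C)c1cc(OC)c(OC)c(OCc2ccccc2)c1
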